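**Retrosynthetic overview**
1. Rhopaloic acid B is a 2,5-cis-disubstituted oxane (ring A: O1, C2–C6). The acrylic acid on C2 is unmasked last from a C2–CH2CO2Et arm (α-methylenation, saponification), and C3/C4 are traced back to a C3=C4 alkene.
2. Key disconnection C5–C1′ (ring carbon to first chain carbon): one-pot hydroboration and copper-catalysed anti-SN2′ allyl–alkyl coupling. The partners are the C16 hydrocarbon (3E,7E)-4,8,12-trimethyltrideca-1,3,7,11-tetraene (fragment 2, two steps from farnesol) and a 3,6-dihydro-2H-pyran-3-yl phosphate (fragment 1).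
3. Enabling feature: in ring A, C3 and C4 (between stereocentre C2 and C5) are bare CH2 groups, and C5 is flanked by the unsubstituted C6H2–O1, so C3–C4–C5 can serve as an allylic triad. A C3–O bond that is absent from the target is set trans to the C2 arm; it relays the C2 configuration to C5 and is expelled in the same step.
4. Ring order: ring A is the only ring and is made first, by Achmatowicz ring expansion of a furyl carbinol whose stereocentre (future C2) comes from a Noyori hydrogenation. C6 is then reduced to CH2 and the C3 ketone to the relay alcohol.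

Key step: step 8

Remark: the target is taken as (2R,5R), with the two ring substituents cis; ring atoms keep the target numbering O1, C2–C6 throughout, chain atoms are C1′ onward from the ring, and homofarnesyl = (3E,7E)-4,8,12-trimethyltrideca-3,7,11-trien-1-yl.

Step 1
Reactants: 1 ethyl 3-(furan-2-yl)-3-oxopropanoate
Product: 2 ethyl (3S)-3-(furan-2-yl)-3-hydroxypropanoate
Conditions: H2 (10 bar), RuCl2[(R)-BINAP] (0.5 mol %), EtOH, 50 °C
Reagents that add atoms: none
Why: Noyori asymmetric hydrogenation of a β-keto ester, in which chelation of the keto ester to the ruthenium–(R)-BINAP hydride fixes the face of hydride delivery (the same spatial sense that turns acetoacetates into (R)-3-hydroxybutanoates, named S here because furyl outranks CH2CO2Et), so that the future C2 is set while the furan stays untouched.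

Step 2
Reactants: 2 ethyl (3S)-3-(furan-2-yl)-3-hydroxypropanoate
Product: 3 ethyl [(2S)-6-hydroxy-3-oxo-3,6-dihydro-2H-pyran-2-yl]acetate (both C6 anomers)
Conditions: m-CPBA, CH2Cl2, 0 °C to rt
Reagents that add atoms: m-CPBA (3-chloroperoxybenzoic acid), O=C(OO)c1cccc(Cl)c1
Why: Achmatowicz rearrangement, in which peracid oxidation of the electron-rich furan gives the cis-enedione whose aldehyde is captured by the carbinol OH to close ring A (O1–C6 bond) without touching C2, the anomeric mixture being irrelevant because C6 becomes CH2 in step 3.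

Step 3
Reactants: 3 ethyl [(2S)-6-hydroxy-3-oxo-3,6-dihydro-2H-pyran-2-yl]acetate
Product: 4 ethyl [(2S)-3-oxo-3,6-dihydro-2H-pyran-2-yl]acetate
Conditions: Et3SiH, CF3CO2H, CH2Cl2, −40 to 0 °C
Reagents that add atoms: none
Why: Ionic lactol reduction (Kishi-type), in which the acid ionises only the C6–OH to the ring oxocarbenium ion, which takes hydride from the silane while enone and ester are inert to it, so both anomers converge on one compound.

Step 4
Reactants: 4 ethyl [(2S)-3-oxo-3,6-dihydro-2H-pyran-2-yl]acetate
Product: 5 ethyl [(2S,3R)-3-hydroxy-3,6-dihydro-2H-pyran-2-yl]acetate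
Conditions: NaBH4, CeCl3·7H2O, MeOH, −78 °C
Reagents that add atoms: none
Why: Luche 1,2-reduction, in which axial hydride attack on the half-chair with the C2 arm pseudoequatorial should give the pseudoequatorial C3–OH trans to the arm, and any cis epimer should lactonise onto the arm and be removed by chromatography.

Step 5
Reactants: 5 ethyl [(2S,3R)-3-hydroxy-3,6-dihydro-2H-pyran-2-yl]acetate
Product: 6 ethyl [(2S,3R)-3-(diethoxyphosphoryloxy)-3,6-dihydro-2H-pyran-2-yl]acetate
Conditions: ClP(O)(OEt)2, pyridine, DMAP (cat.), CH2Cl2, 0 °C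
Reagents that add atoms: diethyl chlorophosphate, CCOP(=O)(Cl)OCC
Why: O-phosphorylation of a secondary allylic alcohol under nucleophilic catalysis, which forms only the O–P bond so that the C3 configuration is retained.

Step 6
Reactants: 7 (2E,6E)-farnesol
Product: 8 (2E,6E)-farnesal
Conditions: [Cu(MeCN)4]OTf (5 mol %), 2,2′-bipyridine, TEMPO, N-methylimidazole, air, MeCN, rt
Reagents that add atoms: none
Why: Copper/nitroxyl-catalysed aerobic oxidation of a primary allylic alcohol, which stops at the enal and is mild enough to keep the 2E geometry.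

Step 7
Reactants: 8 (2E,6E)-farnesal
Product: 9 (3E,7E)-4,8,12-trimethyltrideca-1,3,7,11-tetraene
Conditions: Ph3PCH3Br, n-BuLi, THF, 0 °C to rt
Reagents that add atoms: methyltriphenylphosphonium bromide, C[P+](c1ccccc1)(c1ccccc1)c1ccccc1.[Br-]
Why: Wittig methylenation, in which the non-stabilised ylide adds 1,2 to the enal and leaves the existing trisubstituted alkenes unchanged, as in the established conversion of geranial into its triene homologue.

Step 8
Reactants: 9 (3E,7E)-4,8,12-trimethyltrideca-1,3,7,11-tetraene (fragment 2); 6 ethyl [(2S,3R)-3-(diethoxyphosphoryloxy)-3,6-dihydro-2H-pyran-2-yl]acetate (fragment 1)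
Product: 12 ethyl [(2S,5R)-5-homofarnesyl-5,6-dihydro-2H-pyran-2-yl]acetate, via B-homofarnesyl-9-BBN 10 (not isolated), via potassium tert-butoxyborate 11 (not isolated)
Conditions: 9 (slight excess), 9-BBN dimer, THF, 0 °C to rt; then KOt-Bu, CuOAc (10 mol %), 6, THF, 50 °C
Reagents that add atoms: none
Why: 9-BBN should add only to the terminal, monosubstituted C=C at the diene end of 9 (boron on the CH2 terminus), KOt-Bu turns borane 10 into borate 11, and boron-to-copper transmetalation gives a homofarnesyl complex of monovalent copper. This complex attacks C5 of the C4=C5 bond of 6 on the face opposite to the pseudoaxial C3 phosphate, giving a γ-σ-allyl species of trivalent copper that reductively eliminates before it can equilibrate, so that C5–C1′ forms while the phosphate leaves and the alkene moves to C3=C4. The closest known reaction type is the copper-catalysed, γ-selective and 1,3-anti-stereospecific allyl–alkyl coupling of secondary allylic phosphates with alkyl-9-BBN reagents, the catalytic relative of the anti-SN2′ substitution of cyclohex-2-enyl esters by organocopper reagents. No ring is closed; the one new stereocentre, C5, is controlled by the sacrificial C3–O stereocentre, which stands trans to the C2 arm, so that anti attack puts the chain cis to that arm (5R). The step needs γ over α attack, anti over syn delivery, substitution over elimination and retention of the chain geometry: C5 lies next to the unsubstituted C6H2 whereas C3 lies next to the substituted C2, KOt-Bu in THF is the anti-selective regime of this coupling, all alkoxide is bound in 11 so that the ester and the β-alkoxy unit see no free base, and the chain is passed on as a two-electron nucleophile so that no homoallyl radical can scramble the C3′=C4′ bond. In one operation the step thus joins the 16 chain carbons to the ring, sets the last stereocentre and deletes the C3 oxygen.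

Step 9
Reactants: 12 ethyl [(2S,5R)-5-homofarnesyl-5,6-dihydro-2H-pyran-2-yl]acetate
Product: 13 ethyl [(2R,5R)-5-homofarnesyloxan-2-yl]acetate
Conditions: H2 (1 bar), RhCl(PPh3)3 (5 mol %), benzene–EtOH 1:1, rt
Reagents that add atoms: none
Why: Homogeneous hydrogenation gated by alkene coordination, so the cis-1,2-disubstituted ring alkene, one face of which is free of substituents, should be reduced while the three trisubstituted chain alkenes and the ester stay, and no stereocentre is touched (the C2 descriptor changes only because the priorities change).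

Step 10
Reactants: 13 ethyl [(2R,5R)-5-homofarnesyloxan-2-yl]acetate
Product: 15 ethyl 3-(dimethylamino)-2-[(2R,5R)-5-homofarnesyloxan-2-yl]propanoate (both α-epimers), via lithium enolate 14 (not isolated)
Conditions: LiN(i-Pr)2, THF, −78 °C; then CH2=NMe2+ I−, −78 °C to rt
Reagents that add atoms: N,N-dimethylmethyleneiminium iodide (Eschenmoser's salt), C=[N+](C)C.[I-]
Why: Mannich reaction of an ester enolate (first half of the Eschenmoser methylenation), in which kinetic deprotonation at −78 °C gives an enolate too cold to expel the β-alkoxide O1 and the iminium salt traps it, the new α-centre being destroyed in step 11.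

Step 11
Reactants: 15 ethyl 3-(dimethylamino)-2-[(2R,5R)-5-homofarnesyloxan-2-yl]propanoate
Product: 17 ethyl 2-[(2R,5R)-5-homofarnesyloxan-2-yl]prop-2-enoate, via trimethylammonium iodide 16 (not isolated)
Conditions: MeI, MeOH, rt; then DBU, CH2Cl2, rt
Reagents that add atoms: none
Why: N-quaternisation followed by Hofmann-type E1cB elimination, in which trimethylamine is by far the better leaving group than the ring alkoxide, so that the exocyclic methylene forms and ring A stays closed.

Step 12
Reactants: 17 ethyl 2-[(2R,5R)-5-homofarnesyloxan-2-yl]prop-2-enoate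
Product: 19 rhopaloic acid B, via lithium carboxylate 18 (not isolated)
Conditions: LiOH, THF–MeOH–H2O, rt; then 1 M HCl, 0 °C
Reagents that add atoms: lithium hydroxide, [Li+].[OH-]
Why: Saponification by acyl–oxygen cleavage, which is safe because the α-carbon carries no proton, so neither epimerisation nor β-elimination is open, and brief cold acidification leaves the polyene intact.

**Compound list**
1 | ethyl 3-(furan-2-yl)-3-oxopropanoate | CCOC(=O)CC(=O)c1ccco1 | starting material
2 | ethyl (3S)-3-(furan-2-yl)-3-hydroxypropanoate | CCOC(=O)C[C@H](O)c1ccco1 | intermediate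
3 | ethyl [(2S)-6-hydroxy-3-oxo-3,6-dihydro-2H-pyran-2-yl]acetate, both C6 anomers | CCOC(=O)C[C@H]1C(=O)C=CC(O)O1 | intermediate
4 | ethyl [(2S)-3-oxo-3,6-dihydro-2H-pyran-2-yl]acetate | CCOC(=O)C[C@H]1C(=O)C=CCO1 | intermediate
5 | ethyl [(2S,3R)-3-hydroxy-3,6-dihydro-2H-pyran-2-yl]acetate (2,3-trans) | CCOC(=O)C[C@H]1[C@H](O)C=CCO1 | intermediate
6 | ethyl [(2S,3R)-3-(diethoxyphosphoryloxy)-3,6-dihydro-2H-pyran-2-yl]acetate | CCOC(=O)C[C@H]1[C@H](OP(=O)(OCC)OCC)C=CCO1 | intermediate
7 | (2E,6E)-farnesol | CC(C)=CCC/C(C)=C/CC/C(C)=C/CO | starting material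
8 | (2E,6E)-farnesal | CC(C)=CCC/C(C)=C/CC/C(C)=C/C=O | intermediate
9 | (3E,7E)-4,8,12-trimethyltrideca-1,3,7,11-tetraene | CC(C)=CCC/C(C)=C/CC/C(C)=C/C=C | intermediate
10 | 9-homofarnesyl-9-borabicyclo[3.3.1]nonane | CC(C)=CCC/C(C)=C/CC/C(C)=C/CCB1C2CCCC1CCC2 | intermediate
11 | potassium 9-tert-butoxy-9-homofarnesyl-9-boratabicyclo[3.3.1]nonane | [K+].CC(C)=CCC/C(C)=C/CC/C(C)=C/CC[B-]1(OC(C)(C)C)C2CCCC1CCC2 | intermediate
12 | ethyl [(2S,5R)-5-homofarnesyl-5,6-dihydro-2H-pyran-2-yl]acetate (2,5-cis) | CCOC(=O)C[C@H]1C=C[C@@H](CC/C=C(\C)CC/C=C(\C)CCC=C(C)C)CO1 | intermediate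
13 | ethyl [(2R,5R)-5-homofarnesyloxan-2-yl]acetate | CCOC(=O)C[C@H]1CC[C@@H](CC/C=C(\C)CC/C=C(\C)CCC=C(C)C)CO1 | intermediate
14 | lithium enolate of 13 | [Li+].CCOC([O-])=C[C@H]1CC[C@@H](CC/C=C(\C)CC/C=C(\C)CCC=C(C)C)CO1 | intermediate
15 | ethyl 3-(dimethylamino)-2-[(2R,5R)-5-homofarnesyloxan-2-yl]propanoate, both α-epimers | CCOC(=O)C(CN(C)C)[C@H]1CC[C@@H](CC/C=C(\C)CC/C=C(\C)CCC=C(C)C)CO1 | intermediate
16 | {2-(ethoxycarbonyl)-2-[(2R,5R)-5-homofarnesyloxan-2-yl]ethyl}trimethylammonium iodide | CCOC(=O)C(C[N+](C)(C)C)[C@H]1CC[C@@H](CC/C=C(\C)CC/C=C(\C)CCC=C(C)C)CO1.[I-] | intermediate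
17 | ethyl 2-[(2R,5R)-5-homofarnesyloxan-2-yl]prop-2-enoate | C=C(C(=O)OCC)[C@H]1CC[C@@H](CC/C=C(\C)CC/C=C(\C)CCC=C(C)C)CO1 | intermediate
18 | lithium 2-[(2R,5R)-5-homofarnesyloxan-2-yl]prop-2-enoate | [Li+].C=C(C(=O)[O-])[C@H]1CC[C@@H](CC/C=C(\C)CC/C=C(\C)CCC=C(C)C)CO1 | intermediate
19 | rhopaloic acid B, 2-[(2R,5R)-5-homofarnesyloxan-2-yl]prop-2-enoic acid | C=C(C(=O)O)[C@H]1CC[C@@H](CC/C=C(\C)CC/C=C(\C)CCC=C(C)C)CO1 | target

**Step count and risks**
Total step count: 12. Longest linear sequence: 10 steps (steps 1–5 and 8–12).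

Step 8. The reactive conformer must carry both the C2 arm and the C3 phosphate axial, which slows anti attack on C5. Attack at C3, leakage into syn delivery or loss of the phosphate by elimination may then compete.
- The fallback sets out from 4 and 9 and comes back at 12. It makes the C5–C1′ bond without stereocontrol and sets C5 afterwards by hydrogen delivery.
- Hydrozirconation of the terminal alkene of 9 with Cp2ZrHCl (THF, rt) should give homofarnesylzirconocene chloride F1.
- Under CuBr·SMe2 catalysis with Me3SiCl, F1 should add 1,4 to enone 4 to give silyl enol ether F2 as a C5 epimer mixture.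
- Saegusa–Ito oxidation with Pd(OAc)2 (MeCN, rt) erases that centre and should give the 5-homofarnesyl enone F3. TsNHNH2 in EtOH then gives tosylhydrazone F4.
- Catecholborane (CHCl3, −40 °C), attacking C3 axially as in step 4, followed by NaOAc·3H2O at 60 °C, should give allylic diazene F5 with nitrogen trans to the C2 arm.
- Retro-ene loss of N2 from F5 delivers hydrogen to C5 on the nitrogen-bearing face and moves the alkene to C3=C4, which is 12.

Step 9. Over-reduction of the chain alkenes, or rhodium-induced migration of the ring double bond toward the enol ether position, may erode the material. The fallback sets out from 12 and comes back at 13. It leaves metal catalysis altogether for concerted, metal-free hydrogen transfer from diimide, generated from 2,4,6-triisopropylbenzenesulfonohydrazide and Et3N in 1,2-dichloroethane at 50 °C. Diimide reacts much more slowly as alkene substitution rises and cannot isomerise an allyl ether. This fallback makes no new compound (F0).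

Step 10. The ester enolate may expel the ring oxygen O1 (E1cB ring opening), or enolisation may stay incomplete. The fallback sets out from 13 and comes back at 19. It avoids strong base by moving the methylenation to the aldehyde oxidation level.
- i-Bu2AlH (CH2Cl2, −78 °C) should give [(2R,5R)-5-homofarnesyloxan-2-yl]acetaldehyde F6.
- CH2=NMe2+ I− and Et3N (CH2Cl2, rt) should take F6 through the Mannich base F7 to the 2-substituted propenal F8.
- Pinnick oxidation (NaClO2, NaH2PO4, 2-methyl-2-butene, t-BuOH–H2O) should give 19 directly.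

**Further compounds**
F1 | step 8 | chlorobis(cyclopentadienyl)(homofarnesyl)zirconium | CC(C)=CCC/C(C)=C/CC/C(C)=C/CC[Zr](Cl)(C1C=CC=C1)C1C=CC=C1
F2 | step 8 | ethyl [(2S)-5-homofarnesyl-3-(trimethylsilyloxy)-5,6-dihydro-2H-pyran-2-yl]acetate, both C5 epimers | CCOC(=O)C[C@H]1C(O[Si](C)(C)C)=CC(CC/C=C(\C)CC/C=C(\C)CCC=C(C)C)CO1
F3 | step 8 | ethyl [(2S)-5-homofarnesyl-3-oxo-3,6-dihydro-2H-pyran-2-yl]acetate | CCOC(=O)C[C@H]1C(=O)C=C(CC/C=C(\C)CC/C=C(\C)CCC=C(C)C)CO1
F4 | step 8 | 4-methylbenzenesulfonylhydrazone of F3 | CCOC(=O)C[C@H]1C(=NNS(=O)(=O)c2ccc(C)cc2)C=C(CC/C=C(\C)CC/C=C(\C)CCC=C(C)C)CO1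
F5 | step 8 | ethyl [(2S,3R)-3-diazenyl-5-homofarnesyl-3,6-dihydro-2H-pyran-2-yl]acetate | CCOC(=O)C[C@H]1[C@H](N=N)C=C(CC/C=C(\C)CC/C=C(\C)CCC=C(C)C)CO1
F0 | step 9 | none | none
F6 | step 10 | [(2R,5R)-5-homofarnesyloxan-2-yl]acetaldehyde | O=CC[C@H]1CC[C@@H](CC/C=C(\C)CC/C=C(\C)CCC=C(C)C)CO1
F7 | step 10 | 3-(dimethylamino)-2-[(2R,5R)-5-homofarnesyloxan-2-yl]propanal, both α-epimers | O=CC(CN(C)C)[C@H]1CC[C@@H](CC/C=C(\C)CC/C=C(\C)CCC=C(C)C)CO1
F8 | step 10 | 2-[(2R,5R)-5-homofarnesyloxan-2-yl]prop-2-enal | C=C(C=O)[C@H]1CC[C@@H](CC/C=C(\C)CC/C=C(\C)CCC=C(C)C)CO1
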